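**Remark on the chemistry:** the SMILES carries no stereodescriptor and the structure has no stereocentre or stereogenic double bond, so no step has to set configuration. Compounds 1 and 9 are taken as commercial.

## Structural features

Agrimol C is an achiral trimer of three hexasubstituted benzene rings joined in the order A–B–A by two methylene carbons. Ring B (centre) carries butanoyl at C1, OH at C2, C4 and C6, and the two methylene carbons at C3 and C5. Each methylene is bound to C1' of an outer ring (rings A and A', identical) that carries OH at C2' and C6', CH3 at C3', OCH3 at C4' and butanoyl at C5'. A mirror plane through C1 and C4 of ring B maps one arm onto the other. The fragile elements are seven free phenols on easily oxidised rings, three chelated aryl ketones, and diarylmethane bridges that acid or base can cleave and exchange through ortho-quinone methides. The real difficulty is twofold: the two Ar–CH2–Ar junctions must join different rings without statistical mixing, each at ring carbons flanked by two oxygen-bearing carbons, and the single O-methyl group of ring A must sit on O4', between CH3 and butanoyl. All four ring carbons at the bridges (C3 and C5 of ring B, C1' of rings A and A') are innately nucleophilic, which is why they are normally joined through an electrophilic one-carbon unit. The key step exploits the equivalence of C3 and C5 of ring B and reverses their polarity: as C–I carbons they are electrophilic and are joined in one operation to the bridge carbon, which is carried on ring A as a benzylic zinc nucleophile; the same bridge carbon is para to C4', so while it is still a formyl group it picks out O4' for methylation.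

## Logic of the disconnections

15 to 14. No skeletal bond is cut; the seven phenolic O–H bonds are taken back to seven O–CH2Ph bonds. The organometallic key step needs masked phenols, and benzyl is the ether that can be told apart from the two O–CH3 groups and removed under neutral conditions, where the bridges do not exchange. The forward step must cleave seven benzyl ethers without reducing three aryl ketones.

14 to 12 and two equivalents of 13. The C3–CH2 and C5–CH2 bonds of ring B are cut with reversed polarity: ring B becomes the electrophile (two C–I bonds in 12) and the bridge carbon the nucleophile (C–Zn in 13). In one sentence, the route is a two-fold Negishi coupling of 13 with 12. The cut turns a three-ring, two-bridge problem into one ring B piece and two copies of one ring A piece, and the order A–B–A is fixed by where iodine and zinc sit, so no statistical mixture can arise. The forward step must make two sp2–sp3 bonds at carbons flanked by benzyloxy groups and must tolerate three ketones.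

13 to 8. The C–Zn bond is traced to a C–Cl bond. Zinc insertion into a benzylic chloride tolerates the ketone, so nothing further needs masking. The demand is that Wurtz homocoupling be held back.

8 to 7 to 6. The C–Cl bond is traced to C–OH and then to the formyl group at C1'. This keeps the bridge carbon on ring A from the start of the sequence. The forward reduction must take the aldehyde and leave the butanoyl ketone.

6 to 5. Two O–CH2Ph bonds at O2' and O6' are cut. Protection is placed after the Lewis-acid step so that no benzyl ether meets TiCl4. The demand is O-alkylation of two chelated, flanked phenols.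

5 to 4. The C5'–C(=O) bond is cut (Friedel–Crafts). C5' is the only unsubstituted ring carbon of 4, so regiochemistry is not in question. The demand is acylation of a ring that already carries a formyl group, without loss of that group or of the neighbouring O-methyl.

4 to 3. The O4'–CH3 bond is cut. In 3 the 4-OH is para to the formyl group and is the most acidic and the least hindered hydroxyl, so the formyl group that later becomes the bridge places the methyl ether. The demand is mono-alkylation.

3 to 1. The C1'–CHO bond is cut (Vilsmeier–Haack). The two free positions of 1 are equivalent, so one aldehyde results. The demand is mono-formylation.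

12 to 11. The two C–I bonds at C3 and C5 are cut. These are the only free ring positions of 11 and are activated by three alkoxy groups. The demand is a second iodination next to two benzyloxy groups.

11 to 10. Three O–CH2Ph bonds are cut. The demand is O- rather than C-benzylation of an acylphloroglucinol.

10 to 9. The C1–C(=O) bond is cut (Friedel–Crafts acylation of phloroglucinol). The demand is mono-acylation.

## Other disconnections considered

Alternative 1: the first plan that comes to mind cuts the same Ar–CH2 bonds in their native polarity and inserts formaldehyde between nucleophilic ring carbons. In the forward sense, 10 would be condensed with two equivalents of the ring A monomer A1 and formaldehyde, or the bis-Mannich base A2 of 10 would be heated with A1 so that ortho-quinone methides are trapped. A1 has one nucleophilic carbon and 10 has two, so A1–CH2–A1 dimers, mixed dimers and ring B oligomers should form beside the trimer. The addition to an ortho-quinone methide is reversible under the same conditions, so the bridges would exchange. A1 would still need the regiodefined methyl ether. The chosen plan gives the two rings opposite, fixed roles and forms the bonds irreversibly.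

Alternative 2: ring B could be built last from open-chain material, cutting its C2–C3 and C5–C6 bonds. A 1,5-diarylpentan-3-one A3, assembled from acetone by two aldol condensations and hydrogenation, would be annulated with malonyl dichloride across its two alpha carbons to give the 2,4-bis(arylmethyl)phloroglucinol A4, which would then be butanoylated. After the first C-acylation, the enol oxygen should close a 4-hydroxy-2-pyranone faster than the distal alpha carbon closes the carbocycle. The enolisable butanoyl groups of rings A could not be carried through the aldol assembly of A3, so three Friedel–Crafts acylations would fall on an acid-labile bridged polyphenol at the end, with the O-methyl groups exposed to Lewis acid. The sequence would also be longer.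

Alternative 3: an oxidative union could use ring methyl groups as the bridge carbons. The 3,5-dimethyl ring B compound A5 would be oxidised (Ag2O or DDQ) to the ortho-quinone methide A6 and trapped at the free ring carbon of A1, and the sequence repeated at the second methyl. This is a dehydrogenative C(sp3)–H/C(sp2)–H coupling and needs no protecting groups. However, A1 and every product carry an equally oxidisable ortho-hydroxy methyl group (C3'–CH3), and the new diarylmethane positions are more oxidisable still. No feature of the substrates directs the oxidant to the two methyl groups of A5 only, whereas the chosen plan needs no oxidant at all.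

Key step: step 10

## Steps

Step 1
Reactants: 1 2-methylbenzene-1,3,5-triol (2-methylphloroglucinol)
Product: 3 2,4,6-trihydroxy-3-methylbenzaldehyde, via iminium chloride 2 (not isolated)
Conditions: POCl3, DMF, EtOAc, 0 to 25 °C; then H2O, 60 °C
Reagents that add atoms: N,N-dimethylformamide CN(C)C=O; water O
Why: Vilsmeier–Haack formylation of a phloroglucinol; the two free ring carbons of 1 are equivalent, so a single aldehyde should form, and the iminium salt 2 deactivates the ring against a second formylation before it is hydrolysed.

Step 2
Reactants: 3 2,4,6-trihydroxy-3-methylbenzaldehyde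
Product: 4 2,6-dihydroxy-4-methoxy-3-methylbenzaldehyde
Conditions: Me2SO4 (1.05 equiv), K2CO3 (1.1 equiv), acetone, 25 °C
Reagents that add atoms: dimethyl sulfate COS(=O)(=O)OC
Why: Williamson etherification with one equivalent of base; the 4-OH is para to the formyl group and therefore the most acidic, and it is not flanked by the carbonyl, so its phenoxide should be methylated first, while the two ortho hydroxyls are held back by hydrogen bonding and by the adjacent formyl group.

Step 3
Reactants: 4 2,6-dihydroxy-4-methoxy-3-methylbenzaldehyde
Product: 5 3-butanoyl-2,6-dihydroxy-4-methoxy-5-methylbenzaldehyde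
Conditions: PrCOCl (1.2 equiv), TiCl4 (2.5 equiv), CH2Cl2, 0 to 25 °C; aq. HCl work-up
Reagents that add atoms: butanoyl chloride CCCC(Cl)=O
Why: Friedel–Crafts acylation at the only unsubstituted ring carbon, which lies ortho to a free OH (acylation through the titanium phenoxide) and is still activated by three oxygens, as in the second acylation that gives 2,4-diacylphloroglucinols; TiCl4 at or below 25 °C should spare the methyl ether next to the new ketone.

Step 4
Reactants: 5 3-butanoyl-2,6-dihydroxy-4-methoxy-5-methylbenzaldehyde
Product: 6 2,6-bis(benzyloxy)-3-butanoyl-4-methoxy-5-methylbenzaldehyde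
Conditions: BnBr (2.5 equiv), K2CO3, DMF, 60 °C
Reagents that add atoms: benzyl bromide BrCc1ccccc1
Why: Williamson O-benzylation in a dipolar aprotic solvent, which favours O- over C-alkylation; every ring carbon is substituted and the ring carries two acyl groups, so dearomatising C-benzylation should be slow.

Step 5
Reactants: 6 2,6-bis(benzyloxy)-3-butanoyl-4-methoxy-5-methylbenzaldehyde
Product: 7 1-[2,4-bis(benzyloxy)-3-(hydroxymethyl)-6-methoxy-5-methylphenyl]butan-1-one
Conditions: NaBH4 (0.5 equiv), THF/MeOH, −40 °C
Reagents that add atoms: none
Why: chemoselective hydride reduction; the aldehyde should react far faster than the alkyl aryl ketone, which is shielded by two ortho substituents and a propyl chain.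

Step 6
Reactants: 7 1-[2,4-bis(benzyloxy)-3-(hydroxymethyl)-6-methoxy-5-methylphenyl]butan-1-one
Product: 8 1-[2,4-bis(benzyloxy)-3-(chloromethyl)-6-methoxy-5-methylphenyl]butan-1-one
Conditions: SOCl2 (1.1 equiv), Et3N (1.2 equiv), CH2Cl2, −10 °C; used at once
Reagents that add atoms: thionyl chloride O=S(Cl)Cl
Why: chlorodehydroxylation of an electron-rich benzylic alcohol through its chlorosulfite; the base takes up HCl so that the benzyl ethers and the ionisable chloride are not exposed to acid.

Step 7
Reactants: 9 benzene-1,3,5-triol (phloroglucinol)
Product: 10 1-(2,4,6-trihydroxyphenyl)butan-1-one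
Conditions: PrCOCl (1.0 equiv), AlCl3, PhNO2/CH2Cl2, 0 to 25 °C
Reagents that add atoms: butanoyl chloride CCCC(Cl)=O
Why: Friedel–Crafts mono-acylation of phloroglucinol; the three ring positions are equivalent and the first acyl group, held in an aluminium chelate, slows a second acylation.

Step 8
Reactants: 10 1-(2,4,6-trihydroxyphenyl)butan-1-one
Product: 11 1-[2,4,6-tris(benzyloxy)phenyl]butan-1-one
Conditions: BnBr (3.6 equiv), K2CO3, DMF, 70 °C
Reagents that add atoms: benzyl bromide BrCc1ccccc1
Why: exhaustive Williamson O-benzylation; carbonate in DMF favours O-alkylation of the acylphloroglucinol, and heating drives the two chelated ortho hydroxyls to react.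

Step 9
Reactants: 11 1-[2,4,6-tris(benzyloxy)phenyl]butan-1-one
Product: 12 1-[2,4,6-tris(benzyloxy)-3,5-diiodophenyl]butan-1-one
Conditions: NIS (2.3 equiv), CF3CO2H (cat.), MeCN, 25 °C, dark
Reagents that add atoms: N-iodosuccinimide O=C1CCC(=O)N1I
Why: electrophilic aromatic iodination; C3 and C5 are the only free ring positions and each is ortho to two and para to one alkoxy group, while the twisted ketone deactivates little and the phenyl rings of the benzyl groups are not activated.

Step 10
Reactants: 8 1-[2,4-bis(benzyloxy)-3-(chloromethyl)-6-methoxy-5-methylphenyl]butan-1-one; 12 1-[2,4,6-tris(benzyloxy)-3,5-diiodophenyl]butan-1-one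
Product: 14 1-[2,4,6-tris(benzyloxy)-3,5-bis({[2,6-bis(benzyloxy)-3-butanoyl-4-methoxy-5-methylphenyl]methyl})phenyl]butan-1-one (hepta-O-benzyl agrimol C), via benzylic zinc chloride 13 (not isolated)
Conditions: 8 (2.6 equiv), Zn dust, LiCl, THF, 25 °C; then 12 (1.0 equiv), Pd(OAc)2 (5 mol %), SPhos (10 mol %), THF, 25 to 50 °C
Reagents that add atoms: none
Why: Negishi cross-coupling run twice on one ring: zinc inserts into the C–Cl bond of 8 (LiCl keeps 13 in solution and holds back Wurtz coupling), zerovalent palladium formed from Pd(OAc)2 and SPhos adds oxidatively to a C–I bond of 12, the benzyl group passes from zinc to divalent palladium, and reductive elimination forms the C3–CH2 bond, after which the cycle repeats at C5. The closest known reaction type is the biarylphosphine-promoted coupling of LiCl-solubilised benzylic zinc chlorides with ortho-substituted aryl halides to give diarylmethanes. No ring is closed and no stereocentre is formed. The step needs chemoselectivity for C–I over three ketones, which the low basicity and nucleophilicity of the organozinc should secure. It also needs cross-coupling to outrun benzylic homocoupling and reductive deiodination, which the excess of 13 and the fast reductive elimination from a monoligated palladium centre should secure. Both reacting carbons lie between two benzyloxy groups, but the nucleophile is a primary sp3 carbon, so the new bond is far less congested than a biaryl bond. The order A–B–A is fixed by the positions of iodine and zinc, and because the C–C bonds form irreversibly with no free phenol or quinone methide present, the bridges cannot exchange.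

Step 11
Reactants: 14 hepta-O-benzyl agrimol C
Product: 15 agrimol C, 1-[3,5-bis[(3-butanoyl-2,6-dihydroxy-4-methoxy-5-methylphenyl)methyl]-2,4,6-trihydroxyphenyl]butan-1-one
Conditions: H2 (1 atm), Pd/C (10 %), EtOAc/MeOH, 25 °C
Reagents that add atoms: none
Why: hydrogenolysis of seven benzyl ethers under neutral conditions, which leave the methyl ethers, the diarylmethane bridges and the aryl ketones untouched; each ketone becomes chelated by an ortho hydroxyl as soon as it is freed.

## Compound list

1 | 2-methylbenzene-1,3,5-triol (2-methylphloroglucinol) | Cc1c(O)cc(O)cc1O | starting material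
2 | N-[(2,4,6-trihydroxy-3-methylphenyl)methylidene]-N-methylmethanaminium chloride | C[N+](C)=Cc1c(O)cc(O)c(C)c1O.[Cl-] | intermediate
3 | 2,4,6-trihydroxy-3-methylbenzaldehyde | O=Cc1c(O)cc(O)c(C)c1O | intermediate
4 | 2,6-dihydroxy-4-methoxy-3-methylbenzaldehyde | O=Cc1c(O)cc(OC)c(C)c1O | intermediate
5 | 3-butanoyl-2,6-dihydroxy-4-methoxy-5-methylbenzaldehyde | O=Cc1c(O)c(C(=O)CCC)c(OC)c(C)c1O | intermediate
6 | 2,6-bis(benzyloxy)-3-butanoyl-4-methoxy-5-methylbenzaldehyde | O=Cc1c(OCc2ccccc2)c(C(=O)CCC)c(OC)c(C)c1OCc1ccccc1 | intermediate
7 | 1-[2,4-bis(benzyloxy)-3-(hydroxymethyl)-6-methoxy-5-methylphenyl]butan-1-one | CCCC(=O)c1c(OC)c(C)c(OCc2ccccc2)c(CO)c1OCc1ccccc1 | intermediate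
8 | 1-[2,4-bis(benzyloxy)-3-(chloromethyl)-6-methoxy-5-methylphenyl]butan-1-one | CCCC(=O)c1c(OC)c(C)c(OCc2ccccc2)c(CCl)c1OCc1ccccc1 | intermediate
9 | benzene-1,3,5-triol (phloroglucinol) | Oc1cc(O)cc(O)c1 | starting material
10 | 1-(2,4,6-trihydroxyphenyl)butan-1-one | CCCC(=O)c1c(O)cc(O)cc1O | intermediate
11 | 1-[2,4,6-tris(benzyloxy)phenyl]butan-1-one | CCCC(=O)c1c(OCc2ccccc2)cc(OCc2ccccc2)cc1OCc1ccccc1 | intermediate
12 | 1-[2,4,6-tris(benzyloxy)-3,5-diiodophenyl]butan-1-one | CCCC(=O)c1c(OCc2ccccc2)c(I)c(OCc2ccccc2)c(I)c1OCc1ccccc1 | intermediate
13 | {[2,6-bis(benzyloxy)-3-butanoyl-4-methoxy-5-methylphenyl]methyl}zinc chloride | CCCC(=O)c1c(OC)c(C)c(OCc2ccccc2)c(C[Zn]Cl)c1OCc1ccccc1 | intermediate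
14 | 1-[2,4,6-tris(benzyloxy)-3,5-bis({[2,6-bis(benzyloxy)-3-butanoyl-4-methoxy-5-methylphenyl]methyl})phenyl]butan-1-one | CCCC(=O)c1c(OCc2ccccc2)c(Cc2c(OCc3ccccc3)c(C)c(OC)c(C(=O)CCC)c2OCc2ccccc2)c(OCc2ccccc2)c(Cc2c(OCc3ccccc3)c(C)c(OC)c(C(=O)CCC)c2OCc2ccccc2)c1OCc1ccccc1 | intermediate
15 | agrimol C, 1-[3,5-bis[(3-butanoyl-2,6-dihydroxy-4-methoxy-5-methylphenyl)methyl]-2,4,6-trihydroxyphenyl]butan-1-one | CCCC(=O)c1c(O)c(Cc2c(O)c(C)c(OC)c(C(=O)CCC)c2O)c(O)c(Cc2c(O)c(C)c(OC)c(C(=O)CCC)c2O)c1O | target

## Step count and least certain steps

Total step count: 11. Longest linear sequence: 8 steps (steps 1 to 6, then 10 and 11, from 1). The ring B branch (steps 7 to 9, from 9) joins at step 10.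

Step 10 (key step). Oxidative addition and transmetalation at carbons flanked by two benzyloxy groups may be slow. The organozinc would then be lost to protonation or benzylic homocoupling, and the mono-coupled iodide to reductive deiodination, so the second coupling may stall. The fallback changes the polarity back and needs neither iodine nor zinc. It sets out from 7 and 11: catalytic Sc(OTf)3 in CH2Cl2/hexafluoroisopropanol at 0 °C should ionise 7 to a benzylic cation stabilised by two ortho and one para oxygen, which attacks C3 and then C5 of 11 in a Friedel–Crafts benzylation. Ring A has no free position and cannot react with itself. The fallback comes back to the route at 14 and makes no new compound.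

Step 3. The Lewis acid may attack at the formyl-bearing carbon and cause loss of the formyl group, may stop at O-acylation, or may cleave the methyl ether beside the new ketone through chelation. The fallback introduces the ketone by organometallic chemistry. It sets out from 4, which is benzylated (BnBr, K2CO3, DMF) to 2,6-bis(benzyloxy)-4-methoxy-3-methylbenzaldehyde F1. Bromination at the single free ring carbon (NBS, MeCN) gives 2,6-bis(benzyloxy)-3-bromo-4-methoxy-5-methylbenzaldehyde F2. Acetalisation (HC(OMe)3, TsOH cat., MeOH) gives 1,3-bis(benzyloxy)-4-bromo-2-(dimethoxymethyl)-5-methoxy-6-methylbenzene F3. Bromine–lithium exchange (n-BuLi, THF, −78 °C) and acylation with N-methoxy-N-methylbutanamide give 1-[2,4-bis(benzyloxy)-3-(dimethoxymethyl)-6-methoxy-5-methylphenyl]butan-1-one F4. Hydrolysis of the acetal (1 M HCl, THF) comes back to the route at 6.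

Step 2. Methylation may run on to the dimethyl ether or fall partly on an ortho oxygen, because the mono-anion equilibrates among the three hydroxyls. The fallback sets the pattern by chelation-directed cleavage. It sets out from 3, which is exhaustively methylated (excess Me2SO4, K2CO3, acetone, reflux) to 2,4,6-trimethoxy-3-methylbenzaldehyde F5. AlCl3 in CH2Cl2 then cleaves only the two ethers ortho to the formyl group, through the aluminium chelate, and comes back to the route at 4.

Step 9. The second iodination next to two benzyloxy groups may be slow, and the acid co-catalyst may begin to cleave benzyl ethers or reverse the first iodination. The fallback inverts the order of protection and halogenation. It sets out from 10, whose free phenol ring should be iodinated rapidly (I2, NaHCO3, THF/H2O, 0 °C) to 1-(2,4,6-trihydroxy-3,5-diiodophenyl)butan-1-one F6. O-benzylation (BnBr, K2CO3, DMF) comes back to the route at 12.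

Step 11. Hydrogenolysis of the most hindered ethers may be slow, and prolonged exposure may begin to reduce the aryl ketones at the benzylic carbonyl. The fallback replaces hydrogenolysis by Lewis-acid cleavage with a cation scavenger. It sets out from 14: BCl3 and pentamethylbenzene in CH2Cl2 at −78 °C, quenched cold with MeOH, should remove benzyl ethers much faster than the methyl ethers. It comes back to the route at 15 and makes no new compound.

## Further compounds

F0 | step 10 | none | none
F1 | step 3 | 2,6-bis(benzyloxy)-4-methoxy-3-methylbenzaldehyde | O=Cc1c(OCc2ccccc2)cc(OC)c(C)c1OCc1ccccc1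
F2 | step 3 | 2,6-bis(benzyloxy)-3-bromo-4-methoxy-5-methylbenzaldehyde | O=Cc1c(OCc2ccccc2)c(Br)c(OC)c(C)c1OCc1ccccc1
F3 | step 3 | 1,3-bis(benzyloxy)-4-bromo-2-(dimethoxymethyl)-5-methoxy-6-methylbenzene | COC(OC)c1c(OCc2ccccc2)c(Br)c(OC)c(C)c1OCc1ccccc1
F4 | step 3 | 1-[2,4-bis(benzyloxy)-3-(dimethoxymethyl)-6-methoxy-5-methylphenyl]butan-1-one | CCCC(=O)c1c(OC)c(C)c(OCc2ccccc2)c(C(OC)OC)c1OCc1ccccc1
F5 | step 2 | 2,4,6-trimethoxy-3-methylbenzaldehyde | O=Cc1c(OC)cc(OC)c(C)c1OC
F6 | step 9 | 1-(2,4,6-trihydroxy-3,5-diiodophenyl)butan-1-one | CCCC(=O)c1c(O)c(I)c(O)c(I)c1O
F0 | step 11 | none | none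
A1 | alternative 1 | 1-(4,6-dihydroxy-2-methoxy-3-methylphenyl)butan-1-one | CCCC(=O)c1c(OC)c(C)c(O)cc1O
A2 | alternative 1 | 1-{3,5-bis[(dimethylamino)methyl]-2,4,6-trihydroxyphenyl}butan-1-one | CCCC(=O)c1c(O)c(CN(C)C)c(O)c(CN(C)C)c1O
A3 | alternative 2 | 1,5-bis[2,6-bis(benzyloxy)-4-methoxy-3-methylphenyl]pentan-3-one | O=C(CCc1c(OCc2ccccc2)c(C)c(OC)cc1OCc1ccccc1)CCc1c(OCc2ccccc2)c(C)c(OC)cc1OCc1ccccc1
A4 | alternative 2 | 2,4-bis{[2,6-bis(benzyloxy)-4-methoxy-3-methylphenyl]methyl}benzene-1,3,5-triol | Oc1cc(O)c(Cc2c(OCc3ccccc3)c(C)c(OC)cc2OCc2ccccc2)c(O)c1Cc1c(OCc2ccccc2)c(C)c(OC)cc1OCc1ccccc1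
A5 | alternative 3 | 1-(2,4,6-trihydroxy-3,5-dimethylphenyl)butan-1-one | CCCC(=O)c1c(O)c(C)c(O)c(C)c1O
A6 | alternative 3 | 2-butanoyl-3,5-dihydroxy-4-methyl-6-methylidenecyclohexa-2,4-dien-1-one | CCCC(=O)C1=C(O)C(C)=C(O)C(=C)C1=O
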